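Assumption: atom labels C1–C15 follow germacranolide numbering (C4–C5 epoxide, lactone O on C6, C12 carbonyl, C13 exocyclic CH2, ester on C8, OH on C9, C1=C10 alkene); the SMILES is read as 4R,5R,6S,7R,8R,9R with a 1(10)Z double bond.

**Retrosynthetic overview**
1. Target 31 ← PMB removal ← ring-closing metathesis at C1=C10 (ten-membered ring, formed last) ← C8 senecioylation of adduct 27.
2. Key C7–C8 bond: indium-mediated intermolecular carbonyl allylation of aldehyde 25 (C8–C10, C14) with the 3-(bromomethyl)butenolide 17 (C1–C7, C11–C13, C15). This turns the butenolide into the trans α-methylene-γ-butyrolactone and sets C7 and C8.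
3. 17 ← Pd carbonylative lactonisation of a (Z)-iodo allylic alcohol ← hydroxyl-directed epoxidation (C4, C5) ← Red-Al/I2 ← CBS reduction of an enynone (C6) ← enal 6 + propargyl ether 7.
4. 25 ← methyl (S)-glycerate acetonide 18 (source of C9).
5. Ring order: oxirane (step 8) → butenolide (step 9; becomes the methylene lactone in step 19) → cyclodecene (step 21).

**Route**

Step 1
Reactants: 1 but-3-en-1-ylmagnesium bromide (commercial THF solution, 2 equiv); 2 ethyl but-2-ynoate
Product: 4 ethyl (2E)-3-methylhepta-2,6-dienoate, via bromomagnesium dibutenylcuprate 3 (not isolated)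
Conditions: CuI (1 equiv), THF, −40 → −78 °C; add 2, −78 °C; MeOH then aq NH4Cl at −78 °C
Reagents that add atoms: none
Why: Syn carbocupration (cuprate conjugate addition) of the ynoate and cold protonation with retention put the butenyl group trans to the ester, giving the E alkene that later becomes the trans epoxide.

Step 2
Reactants: 4 ethyl (2E)-3-methylhepta-2,6-dienoate
Product: 5 (2E)-3-methylhepta-2,6-dien-1-ol
Conditions: DIBAL-H (2.2 equiv), CH2Cl2, −78 → 0 °C; Rochelle salt
Reagents that add atoms: none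
Why: DIBAL-H 1,2-reduction of the conjugated ester gives the allylic alcohol without touching either alkene.

Step 3
Reactants: 5 (2E)-3-methylhepta-2,6-dien-1-ol
Product: 6 (2E)-3-methylhepta-2,6-dienal
Conditions: activated MnO2, CH2Cl2, rt
Reagents that add atoms: none
Why: MnO2 allylic oxidation is selective for the allylic alcohol and keeps the E geometry.

Step 4
Reactants: 7 tert-butyldimethyl(prop-2-yn-1-yloxy)silane; 6 (2E)-3-methylhepta-2,6-dienal
Product: 9 rac-(5E)-1-[(tert-butyldimethylsilyl)oxy]-6-methyldeca-5,9-dien-2-yn-4-ol, via lithium acetylide 8 (not isolated)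
Conditions: n-BuLi, THF, −78 °C; then 6, −78 °C; aq NH4Cl
Reagents that add atoms: none
Why: Acetylide 1,2-addition to the enal joins C6 to C7 and brings in C11 and C13.

Step 5
Reactants: 9 rac-enynol
Product: 10 (5E)-1-[(tert-butyldimethylsilyl)oxy]-6-methyldeca-5,9-dien-2-yn-4-one
Conditions: activated MnO2, CH2Cl2, rt
Reagents that add atoms: none
Why: MnO2 oxidation of the doubly activated (allylic and propargylic) alcohol gives the cross-conjugated ketone for asymmetric reduction.

Step 6
Reactants: 10 enynone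
Product: 11 (4R,5E)-1-[(tert-butyldimethylsilyl)oxy]-6-methyldeca-5,9-dien-2-yn-4-ol
Conditions: (R)-Me-CBS (0.5 equiv), catecholborane, CH2Cl2, −78 °C; MeOH, aq NaOH wash
Reagents that add atoms: none
Why: Corey–Bakshi–Shibata reduction in which the 2-methylalkenyl arm acts as the large group and the linear alkynyl arm as the small one, so the (R)-catalyst gives the (R)-carbinol (C6 of the target); catecholborane at −78 °C spares the terminal alkene.

Step 7
Reactants: 11 (R)-enynol
Product: 13 (2Z,4R,5E)-1-[(tert-butyldimethylsilyl)oxy]-2-iodo-6-methyldeca-2,5,9-trien-4-ol, via cyclic sodium alkenylalanate 12 (not isolated)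
Conditions: Red-Al, THF, −20 → 0 °C; EtOAc; then I2, THF, −78 °C; Rochelle salt/Na2S2O3
Reagents that add atoms: iodine, II
Why: Hydroxyl-directed trans-hydroalumination of the propargylic alcohol puts Al on the distal alkyne carbon (C11), and iodinolysis with retention gives the Z iodoalkene with iodine cis to the carbinol.

Step 8
Reactants: 13 (Z)-iodo dienol
Product: 14 (1S,2Z)-1-[(2R,3R)-3-(but-3-en-1-yl)-3-methyloxiran-2-yl]-4-[(tert-butyldimethylsilyl)oxy]-3-iodobut-2-en-1-ol
Conditions: m-CPBA, NaHCO3, CH2Cl2, 0 °C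
Reagents that add atoms: m-CPBA, OOC(=O)c1cccc(Cl)c1
Why: Hydroxyl-directed (Henbest) peracid epoxidation of the electron-rich trisubstituted alkene; A(1,3) strain from the cis C4 methyl fixes the reactive conformer and gives the threo epoxy alcohol (C4 R, C5 R), while the iodoalkene and terminal alkene are too unreactive to compete.

Step 9
Reactants: 14 iodo epoxy alcohol
Product: 15 (5S)-5-[(2R,3R)-3-(but-3-en-1-yl)-3-methyloxiran-2-yl]-3-{[(tert-butyldimethylsilyl)oxy]methyl}furan-2(5H)-one
Conditions: Pd(PPh3)4 (5 mol %), CO (1 atm), Et3N, MeCN, 40 °C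
Reagents that add atoms: carbon monoxide, [C-]#[O+]
Why: Pd-catalysed carbonylative lactonisation: the acyl-palladium formed from the Z vinyl iodide is trapped by the cis C6 hydroxyl, closing the butenolide and adding C12 without touching C6.

Step 10
Reactants: 15 silyl ether
Product: 16 (5S)-5-[(2R,3R)-3-(but-3-en-1-yl)-3-methyloxiran-2-yl]-3-(hydroxymethyl)furan-2(5H)-one
Conditions: HF·pyridine, pyridine, THF, 0 °C → rt
Reagents that add atoms: none
Why: Buffered fluoride desilylation frees the primary allylic alcohol without opening the epoxide or deprotonating the butenolide.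

Step 11
Reactants: 16 hydroxymethyl butenolide
Product: 17 (5S)-3-(bromomethyl)-5-[(2R,3R)-3-(but-3-en-1-yl)-3-methyloxiran-2-yl]furan-2(5H)-one
Conditions: CBr4, PPh3, CH2Cl2, 0 °C
Reagents that add atoms: carbon tetrabromide, BrC(Br)(Br)Br
Why: Appel bromination converts the primary allylic alcohol to the allylic bromide under near-neutral conditions.

Step 12
Reactants: 18 methyl (4S)-2,2-dimethyl-1,3-dioxolane-4-carboxylate
Product: 19 (4S)-N-methoxy-N,2,2-trimethyl-1,3-dioxolane-4-carboxamide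
Conditions: MeNH(OMe)·HCl, i-PrMgCl, THF, −20 °C; aq NH4Cl
Reagents that add atoms: N,O-dimethylhydroxylamine hydrochloride, CNOC.Cl
Why: Weinreb amide formation by aminolysis of the ester with the magnesium amide; the stereocentre (future C9) is not touched.

Step 13
Reactants: 19 Weinreb amide
Product: 20 1-[(4S)-2,2-dimethyl-1,3-dioxolan-4-yl]ethan-1-one
Conditions: MeMgBr, THF, 0 °C; aq NH4Cl
Reagents that add atoms: methylmagnesium bromide, C[Mg]Br
Why: Weinreb ketone synthesis; the chelated tetrahedral adduct stops at the methyl ketone and brings in C14.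

Step 14
Reactants: 20 methyl ketone
Product: 21 (4R)-2,2-dimethyl-4-(prop-1-en-2-yl)-1,3-dioxolane
Conditions: Ph3PCH3Br (slight excess over base), KOt-Bu, THF, 0 °C
Reagents that add atoms: methyltriphenylphosphonium bromide, C[P+](c1ccccc1)(c1ccccc1)c1ccccc1.[Br-]
Why: Wittig methylenation gives the isopropenyl group; with no free base and low temperature the α-alkoxy centre is not epimerised (the descriptor changes from S to R only through CIP priorities).

Step 15
Reactants: 21 isopropenyl dioxolane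
Product: 22 (2R)-3-methylbut-3-ene-1,2-diol
Conditions: 80% aq AcOH, 40 °C
Reagents that add atoms: none
Why: Acid-catalysed acetonide hydrolysis frees the diol.

Step 16
Reactants: 22 diol
Product: 23 (4R)-2-(4-methoxyphenyl)-4-(prop-1-en-2-yl)-1,3-dioxolane (both acetal epimers)
Conditions: 4-MeOC6H4CH(OMe)2, PPTS (cat.), CH2Cl2, rt
Reagents that add atoms: 4-methoxybenzaldehyde dimethyl acetal, COC(OC)c1ccc(OC)cc1
Why: Transacetalisation ties the diol as a p-methoxybenzylidene acetal so that the two oxygens can be told apart in the next step.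

Step 17
Reactants: 23 p-methoxybenzylidene acetal
Product: 24 (2R)-2-[(4-methoxybenzyl)oxy]-3-methylbut-3-en-1-ol
Conditions: DIBAL-H (3 equiv), CH2Cl2, −78 → 0 °C; Rochelle salt
Reagents that add atoms: none
Why: Regioselective reductive acetal opening: aluminium binds the less hindered primary oxygen, leaving the PMB ether on the secondary (C9) oxygen.

Step 18
Reactants: 24 primary alcohol
Product: 25 (2R)-2-[(4-methoxybenzyl)oxy]-3-methylbut-3-enal
Conditions: Dess–Martin periodinane, NaHCO3, CH2Cl2, 0 °C; used crude at once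
Reagents that add atoms: none
Why: Buffered Dess–Martin oxidation gives the α-alkoxy β,γ-unsaturated aldehyde without base, so it neither epimerises nor moves into conjugation.

Step 19
Reactants: 17 bromomethyl butenolide; 25 aldehyde
Product: 27 (4R,5S)-5-[(2R,3R)-3-(but-3-en-1-yl)-3-methyloxiran-2-yl]-4-{(1R,2R)-1-hydroxy-2-[(4-methoxybenzyl)oxy]-3-methylbut-3-en-1-yl}-3-methylidenedihydrofuran-2(3H)-one, via allylindium dibromide 26 (not isolated)
Conditions: In powder, THF/H2O (3:1), rt
Reagents that add atoms: none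
Why: Indium-mediated Barbier carbonyl allylation with γ-attack through a chair transition state: the aldehyde adds to the butenolide face anti to the C6 substituent (C7, trans lactone), the ring-locked E-type allyl geometry with the aldehyde substituent equatorial gives the 7,8-anti adduct (C8 R), and chelation of the α-OPMB group to indium favours the same 8,9-syn product.

Step 20
Reactants: 27 Barbier adduct; 28 3-methylbut-2-enoic acid (senecioic acid)
Product: 29 (1R,2R)-1-{(2S,3R)-2-[(2R,3R)-3-(but-3-en-1-yl)-3-methyloxiran-2-yl]-4-methylidene-5-oxotetrahydrofuran-3-yl}-2-[(4-methoxybenzyl)oxy]-3-methylbut-3-en-1-yl 3-methylbut-2-enoate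
Conditions: DCC, DMAP (cat.), CH2Cl2, 0 °C → rt
Reagents that add atoms: none
Why: Steglich esterification acylates the only free hydroxyl (C8) and, by using the acid and no strong base, avoids deconjugation of the senecioyl group.

Step 21
Reactants: 29 diene
Product: 30 (4R,5R,6S,7R,8R,9R,1(10)Z)-4,5-epoxy-9-[(4-methoxybenzyl)oxy]-8-(3-methylbut-2-enoyloxy)germacra-1(10),11(13)-dien-12,6-olide
Conditions: Grubbs II (20 mol %, in portions), 1,4-benzoquinone (cat.), toluene (1 mM), 80 °C
Reagents that add atoms: none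
Why: Ring-closing metathesis between the terminal alkene and the isopropenyl group closes the ten-membered ring; ring strain makes the cis (Z) trisubstituted cyclodecene the favoured product, and the electron-poor methylene lactone and senecioate do not take part.

Step 22
Reactants: 30 PMB ether
Product: 31 (4R,5R,6S,7R,8R,9R,1(10)Z)-4,5-epoxy-9-hydroxy-8-(3-methylbut-2-enoyloxy)germacra-1(10),11(13)-dien-12,6-olide (CNP0188779.3)
Conditions: DDQ, CH2Cl2/pH 7 buffer (10:1), 0 °C
Reagents that add atoms: none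
Why: Oxidative PMB cleavage under buffered, non-acidic conditions frees the C9 hydroxyl without transannular epoxide opening or acyl migration.

**Compound list**
1 | but-3-en-1-ylmagnesium bromide | C=CCC[Mg]Br | starting material
2 | ethyl but-2-ynoate | CC#CC(=O)OCC | starting material
3 | bromomagnesium di(but-3-en-1-yl)cuprate | C=CCC[Cu-]CCC=C.[Mg+]Br | intermediate (not isolated)
4 | ethyl (2E)-3-methylhepta-2,6-dienoate | CCOC(=O)/C=C(\C)CCC=C | intermediate
5 | (2E)-3-methylhepta-2,6-dien-1-ol | OC/C=C(\C)CCC=C | intermediate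
6 | (2E)-3-methylhepta-2,6-dienal | O=C/C=C(\C)CCC=C | intermediate
7 | tert-butyldimethyl(prop-2-yn-1-yloxy)silane | C#CCO[Si](C)(C)C(C)(C)C | starting material
8 | lithium 3-[(tert-butyldimethylsilyl)oxy]prop-1-yn-1-ide | [Li]C#CCO[Si](C)(C)C(C)(C)C | intermediate (not isolated)
9 | rac-(5E)-1-[(tert-butyldimethylsilyl)oxy]-6-methyldeca-5,9-dien-2-yn-4-ol | OC(/C=C(\C)CCC=C)C#CCO[Si](C)(C)C(C)(C)C | intermediate
10 | (5E)-1-[(tert-butyldimethylsilyl)oxy]-6-methyldeca-5,9-dien-2-yn-4-one | O=C(/C=C(\C)CCC=C)C#CCO[Si](C)(C)C(C)(C)C | intermediate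
11 | (4R,5E)-1-[(tert-butyldimethylsilyl)oxy]-6-methyldeca-5,9-dien-2-yn-4-ol | O[C@H](/C=C(\C)CCC=C)C#CCO[Si](C)(C)C(C)(C)C | intermediate
12 | sodium bis(2-methoxyethoxy) cyclic alkenylalanate of 11 (1,2-oxaaluminole ate complex) | [Na+].COCCO[Al-]1(OCCOC)O[C@H](/C=C(\C)CCC=C)C=C1CO[Si](C)(C)C(C)(C)C | intermediate (not isolated)
13 | (2Z,4R,5E)-1-[(tert-butyldimethylsilyl)oxy]-2-iodo-6-methyldeca-2,5,9-trien-4-ol | O[C@H](/C=C(\C)CCC=C)/C=C(\I)CO[Si](C)(C)C(C)(C)C | intermediate
14 | (1S,2Z)-1-[(2R,3R)-3-(but-3-en-1-yl)-3-methyloxiran-2-yl]-4-[(tert-butyldimethylsilyl)oxy]-3-iodobut-2-en-1-ol | O[C@H]([C@H]1O[C@]1(C)CCC=C)/C=C(\I)CO[Si](C)(C)C(C)(C)C | intermediate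
15 | (5S)-5-[(2R,3R)-3-(but-3-en-1-yl)-3-methyloxiran-2-yl]-3-{[(tert-butyldimethylsilyl)oxy]methyl}furan-2(5H)-one | O=C1O[C@H]([C@H]2O[C@]2(C)CCC=C)C=C1CO[Si](C)(C)C(C)(C)C | intermediate
16 | (5S)-5-[(2R,3R)-3-(but-3-en-1-yl)-3-methyloxiran-2-yl]-3-(hydroxymethyl)furan-2(5H)-one | O=C1O[C@H]([C@H]2O[C@]2(C)CCC=C)C=C1CO | intermediate
17 | (5S)-3-(bromomethyl)-5-[(2R,3R)-3-(but-3-en-1-yl)-3-methyloxiran-2-yl]furan-2(5H)-one | O=C1O[C@H]([C@H]2O[C@]2(C)CCC=C)C=C1CBr | intermediate
18 | methyl (4S)-2,2-dimethyl-1,3-dioxolane-4-carboxylate | COC(=O)[C@@H]1COC(C)(C)O1 | starting material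
19 | (4S)-N-methoxy-N,2,2-trimethyl-1,3-dioxolane-4-carboxamide | CON(C)C(=O)[C@@H]1COC(C)(C)O1 | intermediate
20 | 1-[(4S)-2,2-dimethyl-1,3-dioxolan-4-yl]ethan-1-one | CC(=O)[C@@H]1COC(C)(C)O1 | intermediate
21 | (4R)-2,2-dimethyl-4-(prop-1-en-2-yl)-1,3-dioxolane | C=C(C)[C@@H]1COC(C)(C)O1 | intermediate
22 | (2R)-3-methylbut-3-ene-1,2-diol | OC[C@H](O)C(C)=C | intermediate
23 | (4R)-2-(4-methoxyphenyl)-4-(prop-1-en-2-yl)-1,3-dioxolane (acetal epimers) | C=C(C)[C@@H]1COC(c2ccc(OC)cc2)O1 | intermediate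
24 | (2R)-2-[(4-methoxybenzyl)oxy]-3-methylbut-3-en-1-ol | OC[C@H](OCc1ccc(OC)cc1)C(C)=C | intermediate
25 | (2R)-2-[(4-methoxybenzyl)oxy]-3-methylbut-3-enal | O=C[C@H](OCc1ccc(OC)cc1)C(C)=C | intermediate
26 | {[(5S)-5-[(2R,3R)-3-(but-3-en-1-yl)-3-methyloxiran-2-yl]-2-oxo-2,5-dihydrofuran-3-yl]methyl}indium dibromide (drawn as the RInBr2 part of the sesquibromide) | O=C1O[C@H]([C@H]2O[C@]2(C)CCC=C)C=C1C[In](Br)Br | intermediate (not isolated)
27 | (4R,5S)-5-[(2R,3R)-3-(but-3-en-1-yl)-3-methyloxiran-2-yl]-4-{(1R,2R)-1-hydroxy-2-[(4-methoxybenzyl)oxy]-3-methylbut-3-en-1-yl}-3-methylidenedihydrofuran-2(3H)-one | C=C1C(=O)O[C@H]([C@H]2O[C@]2(C)CCC=C)[C@H]1[C@@H](O)[C@H](OCc1ccc(OC)cc1)C(C)=C | intermediate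
28 | 3-methylbut-2-enoic acid (senecioic acid) | CC(C)=CC(=O)O | starting material
29 | (1R,2R)-1-{(2S,3R)-2-[(2R,3R)-3-(but-3-en-1-yl)-3-methyloxiran-2-yl]-4-methylidene-5-oxotetrahydrofuran-3-yl}-2-[(4-methoxybenzyl)oxy]-3-methylbut-3-en-1-yl 3-methylbut-2-enoate | C=C1C(=O)O[C@H]([C@H]2O[C@]2(C)CCC=C)[C@H]1[C@@H](OC(=O)C=C(C)C)[C@H](OCc1ccc(OC)cc1)C(C)=C | intermediate
30 | (4R,5R,6S,7R,8R,9R,1(10)Z)-4,5-epoxy-9-[(4-methoxybenzyl)oxy]-8-(3-methylbut-2-enoyloxy)germacra-1(10),11(13)-dien-12,6-olide | C=C1C(=O)O[C@H]2[C@H]1[C@@H](OC(=O)C=C(C)C)[C@H](OCc1ccc(OC)cc1)/C(C)=C\CC[C@@]1(C)O[C@H]21 | intermediate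
31 | (4R,5R,6S,7R,8R,9R,1(10)Z)-4,5-epoxy-9-hydroxy-8-(3-methylbut-2-enoyloxy)germacra-1(10),11(13)-dien-12,6-olide | C=C1C(=O)O[C@H]2[C@H]1[C@@H](OC(=O)C=C(C)C)[C@H](O)/C(C)=C\CC[C@@]1(C)O[C@H]21 | target

**Step count and risks**
Total steps: 22. Longest linear sequence: 15 (steps 1–11, then 19–22); the aldehyde branch is 7 steps (12–18).

Most likely to fail:

1. Step 21 (metathesis to a strained ten-membered ring with a trisubstituted alkene next to a bulky ether). Fallback: invert the end game. Set out from 29 and remove the PMB group first (DDQ, CH2Cl2/pH 7 buffer, 0 °C) to give the free allylic alcohol (1R,2R)-1-{(2S,3R)-2-[(2R,3R)-3-(but-3-en-1-yl)-3-methyloxiran-2-yl]-4-methylidene-5-oxotetrahydrofuran-3-yl}-2-hydroxy-3-methylbut-3-en-1-yl 3-methylbut-2-enoate F1. Cyclise this unprotected substrate (Hoveyda–Grubbs II, toluene, high dilution, 80 °C), where the free allylic hydroxyl speeds up metathesis at the neighbouring 1,1-disubstituted alkene and the PMB bulk is gone. This makes metathesis the last step and returns to the route at 31.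

2. Step 19 (the α-alkoxy β,γ-unsaturated aldehyde 25 is labile, and the 8,9-syn outcome depends on chelation agreeing with reagent control). Fallback: take the α-stereocentre out of the coupling. Set out from 17 and run the same indium Barbier reaction with commercial 3-methylbut-2-enal, so that C7 and C8 are set by the reagent alone, giving (4R,5S)-5-[(2R,3R)-3-(but-3-en-1-yl)-3-methyloxiran-2-yl]-4-[(1S)-1-hydroxy-3-methylbut-2-en-1-yl]-3-methylidenedihydrofuran-2(3H)-one F2. A hydroxyl-directed singlet-oxygen ene reaction (O2, tetraphenylporphyrin, hν, CCl4, 0 °C) then sets C9 threo to C8 and forms the isopropenyl group, giving the hydroperoxide (4R,5S)-5-[(2R,3R)-3-(but-3-en-1-yl)-3-methyloxiran-2-yl]-4-[(1R,2R)-2-hydroperoxy-1-hydroxy-3-methylbut-3-en-1-yl]-3-methylidenedihydrofuran-2(3H)-one F3. PPh3 reduces it to the diol (4R,5S)-5-[(2R,3R)-3-(but-3-en-1-yl)-3-methyloxiran-2-yl]-4-[(1R,2R)-1,2-dihydroxy-3-methylbut-3-en-1-yl]-3-methylidenedihydrofuran-2(3H)-one F4. Etherification of what is expected to be the less hindered allylic 9-OH (4-methoxybenzyl trichloroacetimidate, cat. La(OTf)3, toluene, 0 °C) returns to the route at 27; the regioselectivity of this last step is the weak point of the fallback.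

3. Step 6 (enantioselectivity when the ketone carries two unsaturated arms). Fallback: set C6 by asymmetric C–C bond formation instead of oxidation and reduction. Set out from 6 and 7 and add the alkyne to the enal with Me2Zn and a ProPhenol ligand (toluene, 0 °C), using the ligand antipode that gives the (R)-carbinol (checked by Mosher ester analysis). This returns to the route at 11, skips 9 and 10, and makes no new compound.

**Further compounds**
F1 | step 21 | (1R,2R)-1-{(2S,3R)-2-[(2R,3R)-3-(but-3-en-1-yl)-3-methyloxiran-2-yl]-4-methylidene-5-oxotetrahydrofuran-3-yl}-2-hydroxy-3-methylbut-3-en-1-yl 3-methylbut-2-enoate | C=C1C(=O)O[C@H]([C@H]2O[C@]2(C)CCC=C)[C@H]1[C@@H](OC(=O)C=C(C)C)[C@H](O)C(C)=C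
F2 | step 19 | (4R,5S)-5-[(2R,3R)-3-(but-3-en-1-yl)-3-methyloxiran-2-yl]-4-[(1S)-1-hydroxy-3-methylbut-2-en-1-yl]-3-methylidenedihydrofuran-2(3H)-one | C=C1C(=O)O[C@H]([C@H]2O[C@]2(C)CCC=C)[C@H]1[C@@H](O)C=C(C)C
F3 | step 19 | (4R,5S)-5-[(2R,3R)-3-(but-3-en-1-yl)-3-methyloxiran-2-yl]-4-[(1R,2R)-2-hydroperoxy-1-hydroxy-3-methylbut-3-en-1-yl]-3-methylidenedihydrofuran-2(3H)-one | C=C1C(=O)O[C@H]([C@H]2O[C@]2(C)CCC=C)[C@H]1[C@@H](O)[C@H](OO)C(C)=C
F4 | step 19 | (4R,5S)-5-[(2R,3R)-3-(but-3-en-1-yl)-3-methyloxiran-2-yl]-4-[(1R,2R)-1,2-dihydroxy-3-methylbut-3-en-1-yl]-3-methylidenedihydrofuran-2(3H)-one | C=C1C(=O)O[C@H]([C@H]2O[C@]2(C)CCC=C)[C@H]1[C@@H](O)[C@H](O)C(C)=C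
F0 | step 6 | none | none
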